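**Retrosynthetic overview**

1. The target is reached by ionic hydrogenation of a cis-fused bicyclic N,O-hemiketal, with hydride entering the convex face of the oxocarbenium ion (sets C3). The hemiketal comes from an enantioselective aza-Michael addition/hemiketalisation of the N-alkylhydroxylamine onto a 1-acylcyclopentene (sets C6a; C3a follows from the cis ring fusion).
2. The 1-acylcyclopentene comes, after excision of an ester, from a phosphine-catalysed Lu [3+2] annulation of an alk-2-ynyl ketone with tert-butyl acrylate as a traceless ethylene equivalent; this one operation forms C3a–C4 and C5–C6.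
3. Enabling feature: the carbocycle (C3a, C4, C5, C6, C6a) is unsubstituted at C4, C5 and C6, shares its C3a–C6a edge with the isoxazolidine, and carries the O-bearing C3 on C3a. At the ketone oxidation level, C3(=O)–C3a=C6a–C6 is the conjugated enone that a Lu annulation of the ynone C3(=O)–C3a≡C6a–C6H3 delivers, and the same enone then accepts N at C6a and O at C3.
4. Ring order: cyclopentane first, isoxazolidine second. One batch of laterally lithiated 3-picoline serves both side chains: with 8-bromooctanoic acid and propynylmagnesium bromide it leads to the ynone, with 1,12-dibromododecane and doubly Boc-protected hydroxylamine to the hydroxylamine.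

Key step: step 8

Assumption: the quinine-derived primary amine catalyst is taken to expose the C6a face that leads to the (6aR) adduct; should the sense be the reverse, its quinidine-derived pseudo-enantiomer takes its place without other change.

**Route**

Step 1
Reactants: 1 3-methylpyridine
Product: 2 (pyridin-3-ylmethyl)lithium
Conditions: LiN(iPr)2 (1.05 equiv), THF, −78 °C; the deep-red solution is kept at −78 °C and divided at once by cannula between steps 2 and 5, which are run in parallel
Reagents that add atoms: lithium diisopropylamide, CC(C)N([Li])C(C)C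
Why: Lateral lithiation of the methyl group of 3-picoline by the amide base gives the picolyl carbanion, which is stable in THF at −78 °C and is made once for both alkylations; no stereocentre is formed.

Step 2
Reactants: 2 (pyridin-3-ylmethyl)lithium; 3 8-bromooctanoic acid
Product: 5 9-(pyridin-3-yl)nonanoic acid, via lithium 8-bromooctanoate 4 (not isolated)
Conditions: 3 deprotonated with LiN(iPr)2 (1.0 equiv), THF, −78 °C; solution of 2 (1.1 equiv) added, −78 °C to rt; then 1 M HCl to pH 6
Reagents that add atoms: none
Why: The picolyl carbanion displaces the primary bromide of the lithium carboxylate 4 in an SN2 alkylation, the carboxylate being inert towards the carbanion; no stereocentre is formed.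

Step 3
Reactants: 5 9-(pyridin-3-yl)nonanoic acid
Product: 7 N-methoxy-N-methyl-9-(pyridin-3-yl)nonanamide, via acyl imidazolide 6 (not isolated)
Conditions: 1,1'-carbonyldiimidazole, CH2Cl2, rt; then MeNH(OMe)·HCl, rt
Reagents that add atoms: N,O-dimethylhydroxylamine hydrochloride, CNOC.Cl
Why: Weinreb amide formation by carboxyl activation as the acyl imidazolide 6 and aminolysis, which the pyridine ring tolerates; no stereocentre is formed.

Step 4
Reactants: 7 N-methoxy-N-methyl-9-(pyridin-3-yl)nonanamide; 8 prop-1-yn-1-ylmagnesium bromide
Product: 10 12-(pyridin-3-yl)dodec-2-yn-4-one, via magnesium hemiaminal chelate 9 (not isolated)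
Conditions: THF, 0 °C to rt; then 1 M HCl, 0 °C
Reagents that add atoms: none
Why: Weinreb ketone synthesis: the alkynyl Grignard reagent adds once because the chelated adduct 9 survives until the acidic quench, so the alk-2-ynyl ketone forms without over-addition; no stereocentre is formed.

Step 5
Reactants: 2 (pyridin-3-ylmethyl)lithium; 11 1,12-dibromododecane
Product: 12 3-(13-bromotridecyl)pyridine
Conditions: solution of 2 added slowly by cannula to 11 (3 equiv), THF, −78 to 0 °C; product used without storage
Reagents that add atoms: none
Why: SN2 alkylation of the picolyl anion with the symmetrical dibromide, in which inverse addition to an excess of the dibromide suppresses double substitution; no stereocentre is formed.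

Step 6
Reactants: 12 3-(13-bromotridecyl)pyridine; 13 tert-butyl N-[(tert-butoxycarbonyl)oxy]carbamate
Product: 14 tert-butyl N-[(tert-butoxycarbonyl)oxy]-N-[13-(pyridin-3-yl)tridecyl]carbamate
Conditions: K2CO3, DMF, 40 °C
Reagents that add atoms: none
Why: N-alkylation of the acidic N–H of the doubly Boc-protected hydroxylamine by the primary bromide (SN2), the two Boc groups blocking O-alkylation and over-alkylation; no stereocentre is formed.

Step 7
Reactants: 14 tert-butyl N-[(tert-butoxycarbonyl)oxy]-N-[13-(pyridin-3-yl)tridecyl]carbamate
Product: 15 N-[13-(pyridin-3-yl)tridecyl]hydroxylamine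
Conditions: CF3CO2H, CH2Cl2, 0 °C to rt; aq. NaHCO3 work-up under argon
Reagents that add atoms: none
Why: Acidolysis of the N-Boc carbamate and the O-Boc carbonate (loss of isobutene and CO2) frees the N-alkylhydroxylamine, which is kept under argon to avoid air oxidation; no stereocentre is formed.

Step 8
Reactants: 10 12-(pyridin-3-yl)dodec-2-yn-4-one; 16 tert-butyl acrylate
Product: 19 tert-butyl 3-[9-(pyridin-3-yl)nonanoyl]cyclopent-3-ene-1-carboxylate, via allenyl ketone 17 (not isolated), via phosphonium dienolate 18 (not isolated)
Conditions: PBu3 (20 mol%), 16 (3 equiv), toluene, rt, slow addition of 10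
Reagents that add atoms: none
Why: PBu3 isomerises ynone 10 to allenyl ketone 17 and adds to its central carbon (the future C6a), giving phosphonium dienolate 18, a three-carbon 1,3-dipole whose nucleophilic termini are the future C3a and C6; conjugate addition of C3a to the CH2 terminus of acrylate 16 (new C3a–C4 bond) is followed by closure of the resulting ester enolate onto the CH2 terminus of the vinylphosphonium unit (new C5–C6 bond), a proton shift and loss of PBu3, which leaves the C3a=C6a double bond conjugated with the C3 ketone. The closest known reaction type is the Lu phosphine-catalysed [3+2] annulation of buta-2,3-dienoates, but-2-ynoates and allenyl ketones with acrylates. The cyclopentene ring closes in a stepwise, formally 5-endo-trig Michael mode (or an asynchronous concerted variant), overall a formal [3+2] cycloaddition of the dipole across the acrylate C=C. The only stereocentre formed, the ester-bearing ring carbon, is not controlled and need not be, because it becomes the C5 methylene in step 10; for the same reason the orientation in which the acrylate is taken up is without consequence. The selectivity that matters, cross-annulation instead of self-annulation of 17, is secured by slow addition of 10 to an excess of 16, and the ester is what makes the otherwise unreactive two-carbon C4–C5 unit a competent acceptor.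

Step 9
Reactants: 19 tert-butyl 3-[9-(pyridin-3-yl)nonanoyl]cyclopent-3-ene-1-carboxylate
Product: 20 3-[9-(pyridin-3-yl)nonanoyl]cyclopent-3-ene-1-carboxylic acid
Conditions: CF3CO2H/CH2Cl2 (1:3), 0 °C to rt
Reagents that add atoms: none
Why: Acidolysis of the tert-butyl ester (tert-butyl cation lost as isobutene) leaves the conjugated enone and the pyridine untouched; the existing stereocentre is unaffected and inconsequential.

Step 10
Reactants: 20 3-[9-(pyridin-3-yl)nonanoyl]cyclopent-3-ene-1-carboxylic acid
Product: 22 1-(cyclopent-1-en-1-yl)-9-(pyridin-3-yl)nonan-1-one, via thiohydroxamate ester 21 (not isolated)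
Conditions: N-hydroxypyridine-2-thione, N,N'-dicyclohexylcarbodiimide, 4-(dimethylamino)pyridine (cat.), CH2Cl2, 0 °C to rt, dark; then t-BuSH, visible light (tungsten lamp), rt
Reagents that add atoms: none
Why: Barton reductive decarboxylation: the thiohydroxamate ester 21 fragments in a radical chain to CO2 and the secondary ring radical, which takes a hydrogen atom from t-BuSH, so that the ester-bearing carbon becomes the C5 methylene and the only stereocentre of 20 is erased.

Step 11
Reactants: 22 1-(cyclopent-1-en-1-yl)-9-(pyridin-3-yl)nonan-1-one; 15 N-[13-(pyridin-3-yl)tridecyl]hydroxylamine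
Product: 24 (3aS,6aR)-1-[13-(pyridin-3-yl)tridecyl]-3-[8-(pyridin-3-yl)octyl]hexahydro-1H-cyclopenta[c]isoxazol-3-ol, via hydroxyamino ketone 23 (not isolated)
Conditions: 9-amino-9-deoxy-epi-quinine [(8α,9S)-6'-methoxycinchonan-9-amine] (20 mol%), CF3CO2H (40 mol%), toluene, 0 °C, slow addition of 15, argon
Reagents that add atoms: none
Why: Proposed new method: the chiral primary amine condenses reversibly with the ketone of 22 to an α,β-unsaturated iminium ion in which the cinchona scaffold shields one face of C6a, so that the nitrogen of 15 adds to C6a from the open face, after which protonation at C3a, hydrolysis and addition of the N–OH oxygen to the C3 carbonyl close the isoxazolidine as its hemiketal; C6a is the only centre under catalyst control, because C3a equilibrates through the enol and only the cis isomer 23 can close to the cis-fused bicycle 24, and the C3 hemiketal configuration is immaterial; the closest known reaction types are primary-amine (cinchona) iminium-catalysed sulfa-Michael additions to α-branched enones, the iminium-catalysed aza-Michael/hemiacetalisation of N-protected hydroxylamines with enals, and the uncatalysed formation of isoxazolidin-5-ols from N-alkylhydroxylamines and enones, the new element being a free N-alkylhydroxylamine as nucleophile on an α-branched cyclic enone under asymmetric iminium catalysis.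

Step 12
Reactants: 24 (3aS,6aR)-1-[13-(pyridin-3-yl)tridecyl]-3-[8-(pyridin-3-yl)octyl]hexahydro-1H-cyclopenta[c]isoxazol-3-ol
Product: 26 (3S,3aS,6aR)-1-[13-(pyridin-3-yl)tridecyl]-3-[8-(pyridin-3-yl)octyl]hexahydro-1H-cyclopenta[c]isoxazole, via oxocarbenium trifluoroacetate 25 (not isolated)
Conditions: Et3SiH (5 equiv), CF3CO2H (10 equiv), CH2Cl2, −40 to 0 °C; aq. NaHCO3
Reagents that add atoms: none
Why: Ionic hydrogenation: acid ionises the hemiketal to the cis-fused N,O-oxocarbenium ion 25 and Et3SiH delivers hydride to C3 from the convex face (the face of H3a and H6a, away from the cyclopentane ring), which places H3 cis to H3a and H6a and the pyridyloctyl chain on the concave face, i.e. the (3S) configuration, while the N–O bond and the protonated pyridines are inert.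

**Compound list**

1 | 3-methylpyridine (3-picoline) | Cc1cccnc1 | starting material
2 | (pyridin-3-ylmethyl)lithium (THF solution, used at once) | [Li]Cc1cccnc1 | intermediate
3 | 8-bromooctanoic acid | OC(=O)CCCCCCCBr | starting material
4 | lithium 8-bromooctanoate | [Li+].[O-]C(=O)CCCCCCCBr | intermediate
5 | 9-(pyridin-3-yl)nonanoic acid | OC(=O)CCCCCCCCc1cccnc1 | intermediate
6 | 1-[9-(pyridin-3-yl)nonanoyl]-1H-imidazole (acyl imidazolide) | O=C(CCCCCCCCc1cccnc1)n1ccnc1 | intermediate
7 | N-methoxy-N-methyl-9-(pyridin-3-yl)nonanamide | CON(C)C(=O)CCCCCCCCc1cccnc1 | intermediate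
8 | prop-1-yn-1-ylmagnesium bromide | CC#C[Mg]Br | starting material
9 | bromomagnesium 4-[methoxy(methyl)amino]-12-(pyridin-3-yl)dodec-2-yn-4-olate (chelated tetrahedral adduct) | CON(C)C(O[Mg]Br)(C#CC)CCCCCCCCc1cccnc1 | intermediate
10 | 12-(pyridin-3-yl)dodec-2-yn-4-one | CC#CC(=O)CCCCCCCCc1cccnc1 | intermediate
11 | 1,12-dibromododecane | BrCCCCCCCCCCCCBr | starting material
12 | 3-(13-bromotridecyl)pyridine | BrCCCCCCCCCCCCCc1cccnc1 | intermediate
13 | tert-butyl N-[(tert-butoxycarbonyl)oxy]carbamate | CC(C)(C)OC(=O)NOC(=O)OC(C)(C)C | starting material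
14 | tert-butyl N-[(tert-butoxycarbonyl)oxy]-N-[13-(pyridin-3-yl)tridecyl]carbamate | CC(C)(C)OC(=O)N(CCCCCCCCCCCCCc1cccnc1)OC(=O)OC(C)(C)C | intermediate
15 | N-[13-(pyridin-3-yl)tridecyl]hydroxylamine | ONCCCCCCCCCCCCCc1cccnc1 | intermediate
16 | tert-butyl acrylate (tert-butyl prop-2-enoate) | C=CC(=O)OC(C)(C)C | starting material
17 | 12-(pyridin-3-yl)dodeca-1,2-dien-4-one (allenyl ketone) | C=C=CC(=O)CCCCCCCCc1cccnc1 | intermediate
18 | 12-(pyridin-3-yl)-2-(tributylphosphaniumyl)dodeca-1,3-dien-4-olate (phosphonium dienolate zwitterion) | C=C([P+](CCCC)(CCCC)CCCC)C=C([O-])CCCCCCCCc1cccnc1 | intermediate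
19 | tert-butyl 3-[9-(pyridin-3-yl)nonanoyl]cyclopent-3-ene-1-carboxylate (racemic) | CC(C)(C)OC(=O)C1CC(C(=O)CCCCCCCCc2cccnc2)=CC1 | intermediate
20 | 3-[9-(pyridin-3-yl)nonanoyl]cyclopent-3-ene-1-carboxylic acid (racemic) | OC(=O)C1CC(C(=O)CCCCCCCCc2cccnc2)=CC1 | intermediate
21 | 2-thioxopyridin-1(2H)-yl 3-[9-(pyridin-3-yl)nonanoyl]cyclopent-3-ene-1-carboxylate (thiohydroxamate ester) | S=C1C=CC=CN1OC(=O)C1CC(C(=O)CCCCCCCCc2cccnc2)=CC1 | intermediate
22 | 1-(cyclopent-1-en-1-yl)-9-(pyridin-3-yl)nonan-1-one | O=C(CCCCCCCCc1cccnc1)C1=CCCC1 | intermediate
23 | 1-[(1S,2R)-2-{hydroxy[13-(pyridin-3-yl)tridecyl]amino}cyclopentyl]-9-(pyridin-3-yl)nonan-1-one | O=C(CCCCCCCCc1cccnc1)[C@H]1CCC[C@H]1N(O)CCCCCCCCCCCCCc1cccnc1 | intermediate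
24 | (3aS,6aR)-1-[13-(pyridin-3-yl)tridecyl]-3-[8-(pyridin-3-yl)octyl]hexahydro-1H-cyclopenta[c]isoxazol-3-ol (C3 epimers, both used) | c1cncc(CCCCCCCCCCCCCN2OC(O)(CCCCCCCCc3cccnc3)[C@H]3CCC[C@H]32)c1 | intermediate
25 | (3aS,6aR)-configured bicyclic N,O-oxocarbenium ion (O2=C3 cation derived from 24) as trifluoroacetate | c1cncc(CCCCCCCCCCCCCN2[O+]=C(CCCCCCCCc3cccnc3)[C@H]3CCC[C@H]32)c1.[O-]C(=O)C(F)(F)F | intermediate
26 | (3S,3aS,6aR)-1-[13-(pyridin-3-yl)tridecyl]-3-[8-(pyridin-3-yl)octyl]hexahydro-1H-cyclopenta[c]isoxazole (Pyrinodemin B as drawn) | c1cncc(CCCCCCCCCCCCCN2O[C@@H](CCCCCCCCc3cccnc3)[C@H]3CCC[C@H]32)c1 | target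

**Step count**

Total step count: 12. Longest linear sequence: 9 steps (steps 1, 2, 3, 4, 8, 9, 10, 11, 12).

**Steps most likely to fail**

Step 11 (Proposed new method). The uncatalysed background addition of the hydroxylamine, slow iminium formation with the hindered alkyl ketone and reversible retro-aza-Michael equilibration may erode the enantiomeric purity at C6a. The fallback sets out from enone 22. Compounds 22 and 15 are combined without catalyst (EtOH, rt), the known uncatalysed isoxazolidin-5-ol formation, which gives hemiketal 24 as the racemate, i.e. together with its enantiomer (3aR,6aS)-hemiketal F1. The conditions of step 12 then give 26 together with its enantiomer (3R,3aR,6aS)-isoxazolidine F2. The two are separated by preparative supercritical-fluid chromatography on an amylose tris(3,5-dimethylphenylcarbamate) stationary phase (CO2/MeOH with Et2NH). The fallback comes back to the route at 26.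

Step 8. Self-annulation and oligomerisation of the allenyl ketone, phosphine-initiated oligomerisation of the acrylate, and annulation modes that engage the α'-methylene of the ketone may outcompete the cross-annulation. The fallback runs the same ring-forming annulation at the ester level, where it is best established, and builds the ketone afterwards. It sets out from acrylate 16 (and from picolyllithium 2 for the side chain). Ethyl but-2-ynoate and 16 with PBu3 (toluene, rt) give 1-tert-butyl 3-ethyl cyclopent-3-ene-1,3-dicarboxylate F3. MeNH(OMe)·HCl/iPrMgCl (THF, −20 °C) converts the conjugated ethyl ester selectively into tert-butyl 3-[methoxy(methyl)carbamoyl]cyclopent-3-ene-1-carboxylate F4, the tert-butyl ester being inert. Separately, a further portion of the solution of 2 from step 1 is added to excess 1,7-dibromoheptane (THF, −78 to 0 °C) to give 3-(8-bromooctyl)pyridine F5, which is converted with Mg (THF) into [8-(pyridin-3-yl)octyl]magnesium bromide F6. Addition of F6 to F4 (THF, −40 to 0 °C, then 1 M HCl) gives keto ester 19, where the fallback comes back to the route.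

Step 10. Conjugate addition of the thiol to the enone and inefficient chain propagation (premature collapse of the thiohydroxamate ester) may spoil the decarboxylation. The fallback generates the ring radical reductively and without thiol. It sets out from acid 20, which is converted (N-hydroxyphthalimide, N,N'-diisopropylcarbodiimide, CH2Cl2, rt) into the redox-active ester 1,3-dioxoisoindolin-2-yl 3-[9-(pyridin-3-yl)nonanoyl]cyclopent-3-ene-1-carboxylate F7. Single-electron reduction under visible light (Ru(bpy)3Cl2 as photocatalyst, Hantzsch ester as reductant and hydrogen donor, DMF, blue LED) fragments F7 to CO2, phthalimide and the ring radical, which is reduced to enone 22, where the fallback comes back to the route.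

**Further compounds**

F1 | step 11 | (3aR,6aS)-1-[13-(pyridin-3-yl)tridecyl]-3-[8-(pyridin-3-yl)octyl]hexahydro-1H-cyclopenta[c]isoxazol-3-ol (enantiomer of 24) | c1cncc(CCCCCCCCCCCCCN2OC(O)(CCCCCCCCc3cccnc3)[C@@H]3CCC[C@@H]32)c1
F2 | step 11 | (3R,3aR,6aS)-1-[13-(pyridin-3-yl)tridecyl]-3-[8-(pyridin-3-yl)octyl]hexahydro-1H-cyclopenta[c]isoxazole (enantiomer of 26) | c1cncc(CCCCCCCCCCCCCN2O[C@H](CCCCCCCCc3cccnc3)[C@@H]3CCC[C@@H]32)c1
F3 | step 8 | 1-tert-butyl 3-ethyl cyclopent-3-ene-1,3-dicarboxylate (racemic) | CCOC(=O)C1=CCC(C1)C(=O)OC(C)(C)C
F4 | step 8 | tert-butyl 3-[methoxy(methyl)carbamoyl]cyclopent-3-ene-1-carboxylate (racemic) | CON(C)C(=O)C1=CCC(C1)C(=O)OC(C)(C)C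
F5 | step 8 | 3-(8-bromooctyl)pyridine | BrCCCCCCCCc1cccnc1
F6 | step 8 | [8-(pyridin-3-yl)octyl]magnesium bromide | Br[Mg]CCCCCCCCc1cccnc1
F7 | step 10 | 1,3-dioxoisoindolin-2-yl 3-[9-(pyridin-3-yl)nonanoyl]cyclopent-3-ene-1-carboxylate (racemic) | O=C(ON1C(=O)c2ccccc2C1=O)C1CC(C(=O)CCCCCCCCc2cccnc2)=CC1
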